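**Plan**
- Retrosynthesis: the pentanoyl–ring A bond and the O-protecting groups are cut last. Ring B is then opened across C1'–C2' and C3'–C4' (Alder–Rickert) into a 1-benzyloxy-3-silyloxycyclohexa-1,3-diene already carrying ring A and a 1-alkoxyhex-1-yn-3-one. The diene is cut between the bridge carbon and C1' (aldol condensation).
- Forward: 2,4,6-trihydroxytoluene (ring A) is formylated and benzylated. Aldol condensation with the benzyl enol ether of 2-methylcyclohexane-1,3-dione and conjugate hydrosilylation give the diene. [4+2] addition and loss of ethene then form ring B directly as an arene.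
- Four contiguous ring B atoms (C4'–O, C5'–Me, C6'–O, C1'–CH2) come from the dione; C2'(O)–C3'(butanoyl) comes from the ynone.
- Finish: O6' is methylated, ring A is pentanoylated at its only free carbon, and the benzyl and isopropyl groups are removed. Both leave with BCl3 without carbonyl assistance, so methyl remains only on O6'.
- Stereochemistry: the target has no stereocentre; the benzylidene geometry, the racemic carbinol and the bridgeheads of the cycloadduct are all erased.

Key step: step 9

Remark: ring B locants follow the target (C1' bridge carbon, C2' and C4' hydroxyls, C3' butanoyl, C5' methyl, C6' methoxy); all chiral intermediates are racemic.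

**Step 1**
Reactants: 1 2,4,6-trihydroxytoluene
Product: 3 2,4,6-trihydroxy-3-methylbenzaldehyde, via iminium chloride 2 (not isolated)
Conditions: POCl3 (1.1 equiv), DMF, EtOAc, 0 °C → rt; then H2O, 60 °C
Reagents that add atoms: N,N-dimethylformamide CN(C)C=O; water O
Why: Vilsmeier–Haack formylation of the strongly activated phloroglucinol ring, whose two free positions are equivalent, so one aldehyde should form and a near-stoichiometric charge of reagent limits diformylation.

**Step 2**
Reactants: 3 2,4,6-trihydroxy-3-methylbenzaldehyde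
Product: 4 2,4,6-tris(benzyloxy)-3-methylbenzaldehyde
Conditions: BnBr (3.6 equiv), K2CO3, DMF, 60 °C
Reagents that add atoms: benzyl bromide BrCc1ccccc1
Why: Williamson ether synthesis, in which the formyl group lowers the nucleophilicity of the ring carbon so that O-benzylation should outrun C-benzylation, while warming carries the two hydrogen-bonded hydroxyls through.

**Step 3**
Reactants: 5 2-methylcyclohexane-1,3-dione
Product: 6 3-(benzyloxy)-2-methylcyclohex-2-en-1-one
Conditions: BnOH, TsOH (cat.), toluene, reflux, Dean–Stark trap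
Reagents that add atoms: benzyl alcohol OCc1ccccc1
Why: Acid-catalysed enol ether formation of a symmetric cyclic 1,3-dione with azeotropic removal of water, which can give only one vinylogous ester.

**Step 4**
Reactants: 6 3-(benzyloxy)-2-methylcyclohex-2-en-1-one, 4 2,4,6-tris(benzyloxy)-3-methylbenzaldehyde
Product: 10 (6E)-3-(benzyloxy)-2-methyl-6-{[2,4,6-tris(benzyloxy)-3-methylphenyl]methylidene}cyclohex-2-en-1-one, via lithium enolate 7 (not isolated), via lithium aldolate 8 (not isolated), via mesylate 9 (not isolated)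
Conditions: LiN(iPr)2, THF, −78 °C; then 4; then MsCl, −78 → 0 °C; then DBU, rt
Reagents that add atoms: none
Why: Directed aldol condensation in which kinetic deprotonation of the vinylogous ester occurs at C6, the enolate adds to the aldehyde and mesylation with E1cB elimination gives the conjugated benzylidene with the aryl group turned away from the carbonyl, a sequence that avoids a self-alkylating 2,4,6-trialkoxybenzyl halide.

**Step 5**
Reactants: 10 (6E)-3-(benzyloxy)-2-methyl-6-{[2,4,6-tris(benzyloxy)-3-methylphenyl]methylidene}cyclohex-2-en-1-one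
Product: 11 1-(benzyloxy)-2-methyl-3-[(triethylsilyl)oxy]-4-[2,4,6-tris(benzyloxy)-3-methylbenzyl]cyclohexa-1,3-diene
Conditions: Et3SiH (1.5 equiv), RhCl(PPh3)3 (2 mol%), toluene, 60 °C
Reagents that add atoms: triethylsilane CC[SiH](CC)CC
Why: Rhodium-catalysed 1,4-hydrosilylation of an enone with a monohydrosilane, which puts hydride on the benzylic β-carbon and silicon on oxygen and so fixes the new enol ether double bond on the side of the bridge carbon, the vinylogous ester half being the poorer acceptor.

**Step 6**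
Reactants: 12 trichloroethylene
Product: 13 (E)-1,2-dichloro-1-(propan-2-yloxy)ethene
Conditions: i-PrOH, KH, THF, 0 °C; then 12, −40 °C → rt
Reagents that add atoms: propan-2-ol CC(C)O
Why: Addition of a potassium alkoxide to trichloroethylene by way of dichloroacetylene, the standard entry to 1,2-dichlorovinyl ethers as ynol ether precursors.

**Step 7**
Reactants: 13 (E)-1,2-dichloro-1-(propan-2-yloxy)ethene, 14 butanal
Product: 17 1-(propan-2-yloxy)hex-1-yn-3-ol (racemic), via chloroalkynyl ether 15 (not isolated), via lithium alkoxyacetylide 16 (not isolated)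
Conditions: n-BuLi (2.1 equiv), THF, −78 → −40 °C; then 14, −78 °C; H2O
Reagents that add atoms: none
Why: Dehydrochlorination and chlorine–lithium exchange give the lithium alkoxyacetylide, which undergoes 1,2-addition to the aldehyde; the carbinol centre is racemic and is removed in step 8.

**Step 8**
Reactants: 17 1-(propan-2-yloxy)hex-1-yn-3-ol
Product: 18 1-(propan-2-yloxy)hex-1-yn-3-one
Conditions: MnO2 (activated, excess), CH2Cl2, rt
Reagents that add atoms: none
Why: Oxidation of a propargylic alcohol with MnO2 under neutral conditions, which should avoid the acid-triggered Meyer–Schuster rearrangement of alkoxyalkynyl carbinols.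

**Step 9**
Reactants: 11 1-(benzyloxy)-2-methyl-3-[(triethylsilyl)oxy]-4-[2,4,6-tris(benzyloxy)-3-methylbenzyl]cyclohexa-1,3-diene, 18 1-(propan-2-yloxy)hex-1-yn-3-one
Product: 20 1-{6-(benzyloxy)-5-methyl-2-(propan-2-yloxy)-4-[(triethylsilyl)oxy]-3-[2,4,6-tris(benzyloxy)-3-methylbenzyl]phenyl}butan-1-one, via bicyclo[2.2.2]octadiene adduct 19 (not isolated)
Conditions: 18 (1.5 equiv), toluene, 80 °C; then 130 °C, sealed tube
Reagents that add atoms: none
Why: The diene is locked s-cis and its terminal benzyloxy and internal silyloxy groups both place the largest HOMO coefficient on the benzyl-bearing terminus C1', which bonds to the alkoxy-bearing β-carbon of the ynone while the carbonyl-bearing α-carbon bonds to C4', by a concerted asynchronous [4+2] addition or by Michael addition and ring closure, either path giving adduct 19. On further heating 19 expels its saturated two-carbon bridge as ethene in a retro-Diels–Alder step driven by aromatisation, which is the Alder–Rickert reaction, best known for 1-alkoxy-3-silyloxycyclohexa-1,3-dienes with propiolates and ynones; a β-alkoxy ynone is a less usual and less reactive partner. Ring B is closed by an intermolecular [4+2] cycloaddition that makes C1'–C2' and C3'–C4' in one operation, so no tether or ring-size rule is involved. The two bridgehead stereocentres of 19 form as a racemate and disappear with the ethene, so 20 has none. The step needs regioselectivity, secured by the matched polarisation of the two partners, and a cycloaddition faster than thermal breakdown of the partners, hence 80 °C first (below the expected retro-ene fragmentation of the isopropyl ynol ether and below [1,5]-hydrogen shifts of the diene) and 130 °C only for the extrusion. The secondary alkoxy group is chosen so that O2' can later be freed by BCl3 without help from the carbonyl, which the neighbouring O4' would occupy.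

**Step 10**
Reactants: 20 1-{6-(benzyloxy)-5-methyl-2-(propan-2-yloxy)-4-[(triethylsilyl)oxy]-3-[2,4,6-tris(benzyloxy)-3-methylbenzyl]phenyl}butan-1-one
Product: 22 1-{6-(benzyloxy)-4-methoxy-5-methyl-2-(propan-2-yloxy)-3-[2,4,6-tris(benzyloxy)-3-methylbenzyl]phenyl}butan-1-one, via caesium phenoxide 21 (not isolated)
Conditions: CsF, MeI, DMF, rt
Reagents that add atoms: iodomethane CI
Why: Fluoride cleaves the aryl silyl ether and the phenoxide is methylated in the same flask (Williamson ether synthesis); it is the only free oxygen nucleophile, which fixes the methyl group on O6'.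

**Step 11**
Reactants: 22 1-{6-(benzyloxy)-4-methoxy-5-methyl-2-(propan-2-yloxy)-3-[2,4,6-tris(benzyloxy)-3-methylbenzyl]phenyl}butan-1-one, 23 pentanoic acid
Product: 24 1-{2,4,6-tris(benzyloxy)-3-{[4-(benzyloxy)-3-butanoyl-6-methoxy-5-methyl-2-(propan-2-yloxy)phenyl]methyl}-5-methylphenyl}pentan-1-one
Conditions: (CF3CO)2O, CH2Cl2, 0 °C → rt
Reagents that add atoms: none
Why: Friedel–Crafts acylation by the mixed anhydride at C1 of ring A, the only unsubstituted carbon of the two oxygenated rings and ortho/para to three ether oxygens, with no metal Lewis acid present to cleave benzyl or isopropyl ethers.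

**Step 12**
Reactants: 24 1-{2,4,6-tris(benzyloxy)-3-{[4-(benzyloxy)-3-butanoyl-6-methoxy-5-methyl-2-(propan-2-yloxy)phenyl]methyl}-5-methylphenyl}pentan-1-one
Product: 25 1-{3-[(3-butanoyl-2,4-dihydroxy-6-methoxy-5-methylphenyl)methyl]-2,4,6-trihydroxy-5-methylphenyl}pentan-1-one (CNP0210501.0)
Conditions: BCl3 (excess), C6HMe5, CH2Cl2, −78 → 0 °C; then MeOH
Reagents that add atoms: none
Why: Lewis-acid ether cleavage in which BCl3 removes aryl benzyl and aryl isopropyl ethers at low temperature through stabilised carbocations (trapped by pentamethylbenzene), while the aryl methyl ether, para and not ortho to the butanoyl group and so without chelation assistance, should be retained.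

**Compound list**
1 | 2,4,6-trihydroxytoluene | Cc1c(O)cc(O)cc1O | starting material
2 | N,N-dimethyl(2,4,6-trihydroxy-3-methylbenzylidene)ammonium chloride | C[N+](C)=Cc1c(O)cc(O)c(C)c1O.[Cl-] | intermediate
3 | 2,4,6-trihydroxy-3-methylbenzaldehyde | O=Cc1c(O)cc(O)c(C)c1O | intermediate
4 | 2,4,6-tris(benzyloxy)-3-methylbenzaldehyde | O=Cc1c(OCc2ccccc2)cc(OCc2ccccc2)c(C)c1OCc1ccccc1 | intermediate
5 | 2-methylcyclohexane-1,3-dione | CC1C(=O)CCCC1=O | starting material
6 | 3-(benzyloxy)-2-methylcyclohex-2-en-1-one | CC1=C(OCc2ccccc2)CCCC1=O | intermediate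
7 | lithium 3-(benzyloxy)-2-methylcyclohexa-1,3-dien-1-olate (numbered with the enolate oxygen on C1) | [Li+].[O-]C1=CCCC(OCc2ccccc2)=C1C | intermediate
8 | lithium [4-(benzyloxy)-3-methyl-2-oxocyclohex-3-en-1-yl][2,4,6-tris(benzyloxy)-3-methylphenyl]methanolate (racemic diastereomers) | [Li+].[O-]C(C1CCC(OCc2ccccc2)=C(C)C1=O)c1c(OCc2ccccc2)cc(OCc2ccccc2)c(C)c1OCc1ccccc1 | intermediate
9 | [4-(benzyloxy)-3-methyl-2-oxocyclohex-3-en-1-yl][2,4,6-tris(benzyloxy)-3-methylphenyl]methyl methanesulfonate (racemic diastereomers) | CS(=O)(=O)OC(C1CCC(OCc2ccccc2)=C(C)C1=O)c1c(OCc2ccccc2)cc(OCc2ccccc2)c(C)c1OCc1ccccc1 | intermediate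
10 | (6E)-3-(benzyloxy)-2-methyl-6-{[2,4,6-tris(benzyloxy)-3-methylphenyl]methylidene}cyclohex-2-en-1-one | O=C1C(C)=C(OCc2ccccc2)CC/C1=C\c1c(OCc2ccccc2)cc(OCc2ccccc2)c(C)c1OCc1ccccc1 | intermediate
11 | 1-(benzyloxy)-2-methyl-3-[(triethylsilyl)oxy]-4-[2,4,6-tris(benzyloxy)-3-methylbenzyl]cyclohexa-1,3-diene | CC[Si](CC)(CC)OC1=C(Cc2c(OCc3ccccc3)cc(OCc3ccccc3)c(C)c2OCc2ccccc2)CCC(OCc2ccccc2)=C1C | intermediate
12 | trichloroethylene | ClC=C(Cl)Cl | starting material
13 | (E)-1,2-dichloro-1-(propan-2-yloxy)ethene | CC(C)OC(/Cl)=C\Cl | intermediate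
14 | butanal | CCCC=O | starting material
15 | 1-chloro-2-(propan-2-yloxy)ethyne | ClC#COC(C)C | intermediate
16 | lithium (propan-2-yloxy)ethynide | [Li+].[C-]#COC(C)C | intermediate
17 | 1-(propan-2-yloxy)hex-1-yn-3-ol (racemic) | CCCC(O)C#COC(C)C | intermediate
18 | 1-(propan-2-yloxy)hex-1-yn-3-one | CCCC(=O)C#COC(C)C | intermediate
19 | 1-{1-(benzyloxy)-6-methyl-3-(propan-2-yloxy)-5-[(triethylsilyl)oxy]-4-[2,4,6-tris(benzyloxy)-3-methylbenzyl]bicyclo[2.2.2]octa-2,5-dien-2-yl}butan-1-one (racemic) | CCCC(=O)C1=C(OC(C)C)C2(Cc3c(OCc4ccccc4)cc(OCc4ccccc4)c(C)c3OCc3ccccc3)CCC1(OCc1ccccc1)C(C)=C2O[Si](CC)(CC)CC | intermediate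
20 | 1-{6-(benzyloxy)-5-methyl-2-(propan-2-yloxy)-4-[(triethylsilyl)oxy]-3-[2,4,6-tris(benzyloxy)-3-methylbenzyl]phenyl}butan-1-one | CCCC(=O)c1c(OC(C)C)c(Cc2c(OCc3ccccc3)cc(OCc3ccccc3)c(C)c2OCc2ccccc2)c(O[Si](CC)(CC)CC)c(C)c1OCc1ccccc1 | intermediate
21 | caesium 4-(benzyloxy)-5-butanoyl-3-methyl-6-(propan-2-yloxy)-2-[2,4,6-tris(benzyloxy)-3-methylbenzyl]phenolate (numbered from the phenolate carbon) | [Cs+].CCCC(=O)c1c(OC(C)C)c(Cc2c(OCc3ccccc3)cc(OCc3ccccc3)c(C)c2OCc2ccccc2)c([O-])c(C)c1OCc1ccccc1 | intermediate
22 | 1-{6-(benzyloxy)-4-methoxy-5-methyl-2-(propan-2-yloxy)-3-[2,4,6-tris(benzyloxy)-3-methylbenzyl]phenyl}butan-1-one | CCCC(=O)c1c(OC(C)C)c(Cc2c(OCc3ccccc3)cc(OCc3ccccc3)c(C)c2OCc2ccccc2)c(OC)c(C)c1OCc1ccccc1 | intermediate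
23 | pentanoic acid | CCCCC(=O)O | starting material
24 | 1-{2,4,6-tris(benzyloxy)-3-{[4-(benzyloxy)-3-butanoyl-6-methoxy-5-methyl-2-(propan-2-yloxy)phenyl]methyl}-5-methylphenyl}pentan-1-one | CCCCC(=O)c1c(OCc2ccccc2)c(C)c(OCc2ccccc2)c(Cc2c(OC(C)C)c(C(=O)CCC)c(OCc3ccccc3)c(C)c2OC)c1OCc1ccccc1 | intermediate
25 | 1-{3-[(3-butanoyl-2,4-dihydroxy-6-methoxy-5-methylphenyl)methyl]-2,4,6-trihydroxy-5-methylphenyl}pentan-1-one | CCCCC(=O)c1c(O)c(C)c(O)c(Cc2c(O)c(C(=O)CCC)c(O)c(C)c2OC)c1O | target

**Count and risks**
Total step count: 12. Longest linear sequence: 8 steps (1, 2, 4, 5, 9, 10, 11, 12, from compound 1).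

Most likely to fail, first: step 9. The alkoxy group raises the LUMO of the ynone and both diene termini are fully substituted, so the cycloaddition may be slow. Retro-ene fragmentation of the isopropyl ynol ether, [1,5]-hydrogen migration or protodesilylation of the diene could then consume the partners before ring B closes. The fallback gives up the cycloaddition and joins two aromatic rings by reductive Friedel–Crafts benzylation; it sets out from 1 and 4 and returns to the route at 25. Butanoyl chloride and AlCl3 in nitrobenzene would acylate 1 to 1-(2,4,6-trihydroxy-3-methylphenyl)butan-1-one F1. One equivalent of Me2SO4 with K2CO3 in acetone would methylate the hydroxyl para to the carbonyl to give 1-(2,6-dihydroxy-4-methoxy-3-methylphenyl)butan-1-one F2. F2 and aldehyde 4 with CF3CO2H and Et3SiH in CH2Cl2 would give 1-{2,6-dihydroxy-4-methoxy-3-methyl-5-[2,4,6-tris(benzyloxy)-3-methylbenzyl]phenyl}butan-1-one F3. Acylation with 23 and (CF3CO)2O as in step 11 would give 1-{2,4,6-tris(benzyloxy)-3-[(3-butanoyl-2,4-dihydroxy-6-methoxy-5-methylphenyl)methyl]-5-methylphenyl}pentan-1-one F4. Hydrogenolysis (H2, Pd/C, EtOAc) of the three benzyl ethers would then give 25.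

Second: step 11. Attack of the acylating agent at a carbon flanked by two benzyloxy groups may be slow, so that acid-induced loss or migration of benzyl groups, or ipso attack with scission of the methylene bridge, competes. The fallback reverses the order of acylation and deprotection; it sets out from 22 and returns at 25. BCl3 with pentamethylbenzene (CH2Cl2, −78 → 0 °C) would give 1-{2,4-dihydroxy-6-methoxy-5-methyl-3-[(2,4,6-trihydroxy-3-methylphenyl)methyl]phenyl}butan-1-one F5. Its free phloroglucinol ring would then be C-acylated at the only open position with 23 and BF3·OEt2 at 70 °C, the classical acylphloroglucinol procedure, to give 25.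

Third: step 5. 1,2-Hydrosilylation of the hindered enone, migration of the exocyclic double bond into the ring by a rhodium hydride (isoaromatisation to a phenol), or hydrolysis of the silyl dienol ether on isolation could each divert the material. The fallback separates reduction and enol ether formation; it sets out from 10 and returns at 11. Conjugate reduction with [(Ph3P)CuH]6 in benzene at rt and aqueous work-up would give 3-(benzyloxy)-2-methyl-6-[2,4,6-tris(benzyloxy)-3-methylbenzyl]cyclohex-2-en-1-one F6. Kinetic deprotonation at C6 with LiN(iPr)2 in THF at −78 °C and trapping with Et3SiCl would give 11.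

**Further compounds**
F1 | step 9 | 1-(2,4,6-trihydroxy-3-methylphenyl)butan-1-one | CCCC(=O)c1c(O)cc(O)c(C)c1O
F2 | step 9 | 1-(2,6-dihydroxy-4-methoxy-3-methylphenyl)butan-1-one | CCCC(=O)c1c(O)cc(OC)c(C)c1O
F3 | step 9 | 1-{2,6-dihydroxy-4-methoxy-3-methyl-5-[2,4,6-tris(benzyloxy)-3-methylbenzyl]phenyl}butan-1-one | CCCC(=O)c1c(O)c(Cc2c(OCc3ccccc3)cc(OCc3ccccc3)c(C)c2OCc2ccccc2)c(OC)c(C)c1O
F4 | step 9 | 1-{2,4,6-tris(benzyloxy)-3-[(3-butanoyl-2,4-dihydroxy-6-methoxy-5-methylphenyl)methyl]-5-methylphenyl}pentan-1-one | CCCCC(=O)c1c(OCc2ccccc2)c(C)c(OCc2ccccc2)c(Cc2c(O)c(C(=O)CCC)c(O)c(C)c2OC)c1OCc1ccccc1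
F5 | step 11 | 1-{2,4-dihydroxy-6-methoxy-5-methyl-3-[(2,4,6-trihydroxy-3-methylphenyl)methyl]phenyl}butan-1-one | CCCC(=O)c1c(O)c(Cc2c(O)cc(O)c(C)c2O)c(OC)c(C)c1O
F6 | step 5 | 3-(benzyloxy)-2-methyl-6-[2,4,6-tris(benzyloxy)-3-methylbenzyl]cyclohex-2-en-1-one (racemic) | O=C1C(C)=C(OCc2ccccc2)CCC1Cc1c(OCc2ccccc2)cc(OCc2ccccc2)c(C)c1OCc1ccccc1
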